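## The problem

Compound 17 is an achiral bicoumarin: C8 of a 7-methoxycoumarin (coumarin A) is joined through an ether oxygen to C8' of a 5,7-dihydroxycoumarin (coumarin B). There is no stereocentre, so the task is one of connectivity and regiochemistry. The ether oxygen is flanked on ring A by the C7 methoxy group and the lactone oxygen O1, and on ring B by the C7' hydroxyl and O1'. A direct aryl–oxygen coupling would therefore have to make a tetra-ortho-substituted diaryl ether between two electron-rich rings. The benzene ring of coumarin B carries four oxygens (C5', C7', C8', C8a'), and its lactone must be fused on the oxygen next to C8'; closure on the oxygen para to the ether gives the 6-aryloxy isomer. The limiting groups are the two lactones (opened by hydroxide or alkoxide, reversibly only while the cis-cinnamate geometry is kept), the free phenols of an electron-rich ring that oxidises in base under air, and the single methyl ether at C7, which forbids a late global demethylation. The enabling feature is that the oxygens on C5', C7' and C8a' alternate as in phloroglucinol, a folded triketide, and that C8' is then the α-carbon of an aryloxyacetyl starter unit. Ring B can thus be closed from the open-chain ester 11 by forming C8'–C8a', so the hindered diaryl ether begins as a primary alkyl aryl ether. The ring so formed (12) has a mirror plane through the C8'–O bond, so its two flanking hydroxyls are equivalent and only the para oxygen has to be told apart.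

## Retrosynthesis

**17 ⇒ 16 ⇒ 13 + 14.** The pyranone of coumarin B is made last. Cutting O1'–C2' and C4'–C4a' of 17, with a silyl group added back on O5', leads through 16 to the mono-silylated aryloxyphloroglucinol 13 and ethyl propiolate 14. A Pechmann condensation would need hot mineral acid, and a formylation–Wittig pair costs a step more. The palladium-catalysed phenol–alkynoate annulation runs at room temperature in formic acid and passes through the (Z)-cinnamate 15. C3 and C5 of ring B in 13 are equivalent, and only a free ortho hydroxyl can lactonise, so masking the para oxygen forces closure on a flanking oxygen. The mask must survive formic acid and leave without base, hence triisopropylsilyl.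

**13 ⇒ 12.** Cutting the O–Si bond gives the symmetrical triol 12. The forward step must pick one phenol of three. The para hydroxyl has two ortho hydrogens, while each flanking hydroxyl sits beside the twisted coumarinyloxy group, so a bulky chlorosilane is asked to discriminate on steric grounds.

**12 ⇒ 11.** This is the strategic cut: C8'–C8a' of ring B, which is C6–C1 of the 6-aryloxy-3,5-dioxohexanoate 11. Cutting the diaryl ether instead would demand the tetra-ortho coupling described above. Any other Claisen cut of ring B would put the aryloxy group on a carbon between two carbonyls, reachable only by alkylating a phenol with a secondary 2-halo-1,3-dicarbonyl compound. The chosen cut keeps the aryloxy group at the chain terminus, removes one ring and all three phenols, and leaves an achiral chain. The forward reaction must acylate C6 on carbon in preference to lactonisation through the C5 enol oxygen.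

**11 ⇒ 7 + 8.** Cutting C4–C5 of the chain gives the aryloxyacetyl unit as acid 7 (activated as chloride 9) and an acetoacetate γ-anion equivalent, the bis(silyl enol ether) 8. The lithium–sodium dianion of methyl acetoacetate is the classical alternative, but it is a strong base and nucleophile beside the lactone of ring A. Diene 8 reacts with acid chlorides without base or Lewis acid and gives 11 through silyl enol ether 10 on work-up.

**7 ⇒ 6 ⇒ 4 + 5.** Cutting the O–CH2 bond gives 8-hydroxy-7-methoxycoumarin 4 and tert-butyl bromoacetate 5. This is an SN2 reaction at a primary carbon, indifferent to the two ortho substituents of the phenol. The tert-butyl ester 6 is chosen so that the acid is freed by acidolysis, not by hydroxide.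

**4 ⇒ 1 + 2.** Cutting O1–C2 and C3–C4 of coumarin A gives 2,3-dihydroxy-4-methoxybenzaldehyde 1 and the stabilised ylide 2. The Wittig olefination–lactonisation through cinnamate 3 sets the whole substitution pattern of ring A from a commercial aldehyde, and only the hydroxyl ortho to the formyl group can close the lactone.

## Roads not taken

**Alternative 1:** Ring A is built from an open chain by cutting C4a–C5, with ring B brought in as the differentiated phenol 2,4-bis(benzyloxy)-6-(methoxymethoxy)phenol A1.
- *Key step:* A1 sits on the central carbon of the masked tetraketide methyl (6E)-4-aryloxy-7-methoxy-3,5-dioxohept-6-enoate A2. With Mg(OMe)2, C2 adds to the methoxyenone terminus, methoxide leaves, and ring A aromatises as the benzoate A3.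
- *Merits:* The nucleophile is a β-keto ester carbon, far more acidic than C6 of 11, and the addition–elimination cannot revert. A3 has its two phenols distinguished by chelation to the ester. Ring B arrives with its oxygens already told apart, so nothing like step 6 is needed. In these respects this road is better founded than the chosen one.
- *Weak points:* A2 carries a bulky aryloxy group on a carbon between two ketones, so its ether must come from alkylating hindered A1 with a secondary halide or from acylating an α-aryloxy ketone. A1 itself costs several steps. A2 can also close through oxygen onto the enone terminus. After A3 there remain O-methylation, ester-to-aldehyde adjustment, lactone A, acetal removal, lactone B and two debenzylations beside two coumarin double bonds.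
- *Comparison:* The route would be roughly twice as long. The chosen plan sets against it the SN2 ether, a protecting-group-free ring B from cheap units, and eight steps.

**Alternative 2:** Ring A is closed at C8–C8a by a Dieckmann reaction, with coumarin B pre-made as the phenol 5,7-bis(benzyloxy)-8-hydroxy-2H-chromen-2-one A4.
- *Key step:* The chain is the 6-aryloxy-5-oxo-3-silyloxyhexanoate A5 (silyl taken as tert-butyldimethylsilyl). NaH closes it through the C6 carbanion, and acid-induced loss of silanol aromatises ring A as the 2-aryloxyresorcinol A6.
- *Merits:* C3 is at the alcohol oxidation level, so there is no diketonate to absorb base and no 4-hydroxypyranone pathway. The cyclisation is an ordinary ketone-enolate Dieckmann closure and is kinetically more comfortable than step 5. Elimination gives exactly the resorcinol level ring A needs.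
- *Weak points:* The difficult part of the molecule, the tetraoxygenated ring B with its lactone correctly placed, must already exist in A4 and is not solved by the key step. The β-silyloxy ketone of A5 can eliminate under NaH before it cyclises. A6 is a symmetrical resorcinol, so mono-methylation is a statistical desymmetrisation, followed by annulation and hydrogenolysis beside two coumarin alkenes.
- *Comparison:* The chosen plan puts its key step where the structure is hardest and needs one selective protection instead of a statistical one.

**Alternative 3:** Ring A is assembled by a Diels–Alder reaction forming C4a–C8a and C5–C6.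
- *Key step:* The ketene-acetal diene A7, which carries the aryloxy group of A1 on C2, adds to propynal A8. Loss of methanol and desilylation give the salicylaldehyde A9.
- *Merits:* The route is convergent. The polarised diene fixes the regiochemistry, with no carbon-versus-oxygen acylation question. A9 already holds the C7 methoxy group and the aldehyde and hydroxyl needed for Wittig lactonisation. Its predictability is higher than that of step 5.
- *Weak points:* A7 is a hydrolytically fragile diene bearing four heteroatom substituents and a bulky aryloxy group beside its reacting terminus. A8 is volatile and hazardous. A1 and the long end game on ring B (acetal removal, annulation, double debenzylation) are still required.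
- *Comparison:* The chosen plan accepts a less certain ring closure in exchange for a much shorter route without benzyl ethers.

Key step: step 5

Remarks on the chemistry:
- Diene 8 is taken as the commercial mixture of C1=C2 geometric isomers. This geometry, like that of silyl enol ether 10, does not survive into 11, so both are written without double-bond descriptors.
- 11 is written as the triketo tautomer although it will exist largely in enolised forms.

## Route

Step 1
Reactants: 1 2,3-dihydroxy-4-methoxybenzaldehyde; 2 ethyl (triphenylphosphoranylidene)acetate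
Product: 4 8-hydroxy-7-methoxy-2H-chromen-2-one, via ethyl (2E)-3-(2,3-dihydroxy-4-methoxyphenyl)prop-2-enoate 3 (not isolated)
Conditions: 2 (1.3 equiv), PhNEt2, reflux (ca. 215 °C), N2
Reagents that add atoms: none
Why: Wittig olefination–lactonisation: the stabilised ylide gives cinnamate 3, which at this temperature isomerises about the double bond and lactonises through the ortho hydroxyl with loss of ethanol, a standard coumarin synthesis from free hydroxysalicylaldehydes. The C3 hydroxyl of 1 cannot reach the ester and stays free.

Step 2
Reactants: 4 8-hydroxy-7-methoxy-2H-chromen-2-one; 5 tert-butyl bromoacetate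
Product: 6 tert-butyl 2-[(7-methoxy-2-oxo-2H-chromen-8-yl)oxy]acetate
Conditions: 5 (1.2 equiv), K2CO3, DMF, 20 °C
Reagents that add atoms: none
Why: Williamson ether synthesis: the phenoxide of 4 displaces bromide from an unhindered primary α-bromo ester by SN2, which the two ortho substituents of the phenol do not impede. Carbonate in DMF leaves lactone and tert-butyl ester intact.

Step 3
Reactants: 6 tert-butyl 2-[(7-methoxy-2-oxo-2H-chromen-8-yl)oxy]acetate
Product: 7 2-[(7-methoxy-2-oxo-2H-chromen-8-yl)oxy]acetic acid
Conditions: CF3CO2H, CH2Cl2, 20 °C
Reagents that add atoms: none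
Why: Acidolysis of the tert-butyl ester with loss of 2-methylpropene frees the acid without hydroxide, so the lactone of ring A is never opened. Aryl ethers are inert to these conditions.

Step 4
Reactants: 7 2-[(7-methoxy-2-oxo-2H-chromen-8-yl)oxy]acetic acid; 8 1-methoxy-1,3-bis(trimethylsilyloxy)buta-1,3-diene
Product: 11 methyl 6-[(7-methoxy-2-oxo-2H-chromen-8-yl)oxy]-3,5-dioxohexanoate, via 2-[(7-methoxy-2-oxo-2H-chromen-8-yl)oxy]acetyl chloride 9 (not isolated), via methyl 6-[(7-methoxy-2-oxo-2H-chromen-8-yl)oxy]-5-oxo-3-(trimethylsilyloxy)hex-2-enoate 10 (not isolated)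
Conditions: (COCl)2, cat. DMF, CH2Cl2, 0 → 20 °C, evaporate; 8 (1.5 equiv), CH2Cl2, −78 → 20 °C; 1 M HCl work-up
Reagents that add atoms: oxalyl chloride, O=C(Cl)C(=O)Cl (source of the chlorine of 9; none of its atoms remain in 11)
Why: Acid chloride formation, then γ-acylation of the 1,3-bis(silyl enol ether) 8: its terminal carbon attacks 9 with loss of Me3SiCl to give 10, which acidic work-up hydrolyses to 11, a known route from acid chlorides to 3,5-dioxo esters. No base or Lewis acid is present, so the lactone is not attacked and the triketide is not exposed to cyclising conditions.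

Step 5
Reactants: 11 methyl 6-[(7-methoxy-2-oxo-2H-chromen-8-yl)oxy]-3,5-dioxohexanoate
Product: 12 7-methoxy-8-(2,4,6-trihydroxyphenoxy)-2H-chromen-2-one
Conditions: NaOMe (4 equiv), MeOH, reflux, Ar; then 2 M HCl, 0 °C
Reagents that add atoms: none
Why: Methoxide converts 11 into its 3,5-diketonate, and proton transfer gives a small equilibrium share of the tautomeric enolate at C6, which the α-aryloxy group makes several pK units more accessible than in a methyl ketone; this carbanion adds to the C1 ester carbonyl and expels methoxide, forming C8'–C8a'. The resulting 2-aryloxycyclohexane-1,3,5-trione should tautomerise at once to the phloroglucinol and be deprotonated, which makes the carbon–carbon closure irreversible. The closest known reaction type is the Claisen (Dieckmann-type) cyclisation of 5-oxo esters to cyclohexane-1,3-diones, as in the dimedone synthesis, and its extension to 3,5-dioxohexanoate esters, which sodium alkoxide at high temperature converts into phloroglucinol. The ring closes in the 6-(enolexo)-exo-trig mode. No stereocentre is formed, and 12 has a mirror plane through the C8'–O bond. The selectivity needed is carbon acylation by C6 over oxygen acylation by the C5 enol oxygen (the 4-hydroxy-2-pyranone pathway); the substrate supports it through the acidifying aryloxy group and the conditions through reversibility, since methoxide can return a lactone to the open-chain ester whereas the aromatic phenoxide cannot revert. Any opening of the ring A lactone by methoxide should be reversed on acidification, because the cis geometry of its cinnamate is kept.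

Step 6
Reactants: 12 7-methoxy-8-(2,4,6-trihydroxyphenoxy)-2H-chromen-2-one
Product: 13 8-{2,6-dihydroxy-4-[(triisopropylsilyl)oxy]phenoxy}-7-methoxy-2H-chromen-2-one
Conditions: i-Pr3SiCl (1.05 equiv), imidazole, DMF, −20 → 0 °C
Reagents that add atoms: triisopropylsilyl chloride, CC(C)[Si](Cl)(C(C)C)C(C)C
Why: Regioselective mono-silylation of the least hindered phenol: with a bulky chlorosilane and imidazole the rate is governed by steric access, and the para hydroxyl has two ortho hydrogens. Each flanking hydroxyl sits beside the twisted, di-ortho-substituted coumarinyloxy group and is hydrogen-bonded to the ether oxygen.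

Step 7
Reactants: 13 8-{2,6-dihydroxy-4-[(triisopropylsilyl)oxy]phenoxy}-7-methoxy-2H-chromen-2-one; 14 ethyl propiolate
Product: 16 8-({7-hydroxy-2-oxo-5-[(triisopropylsilyl)oxy]-2H-chromen-8-yl}oxy)-7-methoxy-2H-chromen-2-one, via ethyl (2Z)-3-{2,4-dihydroxy-3-[(7-methoxy-2-oxo-2H-chromen-8-yl)oxy]-6-[(triisopropylsilyl)oxy]phenyl}prop-2-enoate 15 (not isolated)
Conditions: 14 (2 equiv), Pd(OAc)2 (5 mol %), NaOAc, HCO2H, 20 °C
Reagents that add atoms: none
Why: Palladium-catalysed hydroarylation–lactonisation of an electron-rich phenol with an alkynoate: the C–H ortho to a free hydroxyl adds across 14 to give the (Z)-cinnamate 15, which lactonises with the only free ortho hydroxyl, a flanking one, because the para oxygen is silylated. C3 and C5 of ring B are equivalent, so one product is expected, and the first lactone deactivates the ring towards a second annulation.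

Step 8
Reactants: 16 8-({7-hydroxy-2-oxo-5-[(triisopropylsilyl)oxy]-2H-chromen-8-yl}oxy)-7-methoxy-2H-chromen-2-one
Product: 17 8-[(5,7-dihydroxy-2-oxo-2H-chromen-8-yl)oxy]-7-methoxy-2H-chromen-2-one
Conditions: Bu4NF, AcOH, THF, 0 °C
Reagents that add atoms: none
Why: Fluoride-induced cleavage of the aryl silyl ether, driven by Si–F bond formation. Acetic acid buffers the phenoxide so that neither lactone is opened, and the methyl ether is untouched.

## Compound list

1 | 2,3-dihydroxy-4-methoxybenzaldehyde | COc1ccc(C=O)c(O)c1O | starting material
2 | ethyl (triphenylphosphoranylidene)acetate | CCOC(=O)C=P(c1ccccc1)(c1ccccc1)c1ccccc1 | starting material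
3 | ethyl (2E)-3-(2,3-dihydroxy-4-methoxyphenyl)prop-2-enoate | CCOC(=O)/C=C/c1ccc(OC)c(O)c1O | intermediate (not isolated)
4 | 8-hydroxy-7-methoxy-2H-chromen-2-one | COc1ccc2ccc(=O)oc2c1O | intermediate
5 | tert-butyl bromoacetate | CC(C)(C)OC(=O)CBr | starting material
6 | tert-butyl 2-[(7-methoxy-2-oxo-2H-chromen-8-yl)oxy]acetate | COc1ccc2ccc(=O)oc2c1OCC(=O)OC(C)(C)C | intermediate
7 | 2-[(7-methoxy-2-oxo-2H-chromen-8-yl)oxy]acetic acid | COc1ccc2ccc(=O)oc2c1OCC(=O)O | intermediate
8 | 1-methoxy-1,3-bis(trimethylsilyloxy)buta-1,3-diene (mixture of geometric isomers) | COC(O[Si](C)(C)C)=CC(=C)O[Si](C)(C)C | starting material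
9 | 2-[(7-methoxy-2-oxo-2H-chromen-8-yl)oxy]acetyl chloride | COc1ccc2ccc(=O)oc2c1OCC(=O)Cl | intermediate (not isolated)
10 | methyl 6-[(7-methoxy-2-oxo-2H-chromen-8-yl)oxy]-5-oxo-3-(trimethylsilyloxy)hex-2-enoate (geometry undefined) | COC(=O)C=C(O[Si](C)(C)C)CC(=O)COc1c(OC)ccc2ccc(=O)oc12 | intermediate (not isolated)
11 | methyl 6-[(7-methoxy-2-oxo-2H-chromen-8-yl)oxy]-3,5-dioxohexanoate | COC(=O)CC(=O)CC(=O)COc1c(OC)ccc2ccc(=O)oc12 | intermediate
12 | 7-methoxy-8-(2,4,6-trihydroxyphenoxy)-2H-chromen-2-one | COc1ccc2ccc(=O)oc2c1Oc1c(O)cc(O)cc1O | intermediate
13 | 8-{2,6-dihydroxy-4-[(triisopropylsilyl)oxy]phenoxy}-7-methoxy-2H-chromen-2-one | COc1ccc2ccc(=O)oc2c1Oc1c(O)cc(O[Si](C(C)C)(C(C)C)C(C)C)cc1O | intermediate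
14 | ethyl propiolate | C#CC(=O)OCC | starting material
15 | ethyl (2Z)-3-{2,4-dihydroxy-3-[(7-methoxy-2-oxo-2H-chromen-8-yl)oxy]-6-[(triisopropylsilyl)oxy]phenyl}prop-2-enoate | CCOC(=O)/C=C\c1c(O)c(Oc2c(OC)ccc3ccc(=O)oc23)c(O)cc1O[Si](C(C)C)(C(C)C)C(C)C | intermediate (not isolated)
16 | 8-({7-hydroxy-2-oxo-5-[(triisopropylsilyl)oxy]-2H-chromen-8-yl}oxy)-7-methoxy-2H-chromen-2-one | COc1ccc2ccc(=O)oc2c1Oc1c(O)cc(O[Si](C(C)C)(C(C)C)C(C)C)c2ccc(=O)oc12 | intermediate
17 | 8-[(5,7-dihydroxy-2-oxo-2H-chromen-8-yl)oxy]-7-methoxy-2H-chromen-2-one | COc1ccc2ccc(=O)oc2c1Oc1c(O)cc(O)c2ccc(=O)oc12 | target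

## Step count and least certain steps

Total step count: 8. Longest linear sequence: 8 steps (1 → 17).

**Step 5 (key step).** The likely failure is kinetic preference for oxygen acylation: lactonisation through the C5 enol oxygen would remove the substrate as a stabilised enolate that methoxide reopens only slowly. The C6 enolate population may also be too small at the boiling point of methanol. Long exposure to methoxide risks cis-to-trans isomerisation of the opened ring A cinnamate and air oxidation of the electron-rich phenoxide.

Fallback, from 4 to 17: the diaryl ether is made by C–O coupling and ring B is carried in differentiated form.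
- Bromination of commercial 3,5-bis(benzyloxy)benzaldehyde with N-bromosuccinimide ortho to the formyl group should give 3,5-bis(benzyloxy)-2-bromobenzaldehyde F1.
- Ullmann-type coupling of 4 with F1 (CuI, N,N-dimethylglycine, Cs2CO3, dioxane, 90 °C), assisted by the ortho formyl group, should give 3,5-bis(benzyloxy)-2-[(7-methoxy-2-oxo-2H-chromen-8-yl)oxy]benzaldehyde F2.
- Baeyer–Villiger (Dakin-type) oxidation with mCPBA should give 3,5-bis(benzyloxy)-2-[(7-methoxy-2-oxo-2H-chromen-8-yl)oxy]phenyl formate F3.
- Methanolysis (KHCO3, MeOH) should give 8-[2,4-bis(benzyloxy)-6-hydroxyphenoxy]-7-methoxy-2H-chromen-2-one F4, in which only one flanking hydroxyl is free.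
- Annulation with 14 under the conditions of step 7 should give 8-{[5,7-bis(benzyloxy)-2-oxo-2H-chromen-8-yl]oxy}-7-methoxy-2H-chromen-2-one F5.
- BCl3 with pentamethylbenzene at −78 °C should remove the benzyl groups and give 17.

This coupling joins two di-ortho-substituted partners, which is why it is held in reserve.

**Step 6.** The risk is loss of site selectivity: the two flanking hydroxyls are statistically favoured and slightly more acidic, so silylation there with the para oxygen left free would lead to the wrong lactone. Over-silylation at one flanking oxygen in addition to the para oxygen is harmless, since the remaining flanking hydroxyl still closes correctly. Silyl migration under base is a second concern.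

Fallback, from 12 to 17: chelation replaces steric control.
- Vilsmeier–Haack formylation (POCl3, DMF) should give 2,4,6-trihydroxy-3-[(7-methoxy-2-oxo-2H-chromen-8-yl)oxy]benzaldehyde F6.
- Bis-protection with MOMCl and i-Pr2NEt should spare the hydroxyl that is both chelated to the aldehyde and flanked on two sides, giving 2-hydroxy-4,6-bis(methoxymethoxy)-3-[(7-methoxy-2-oxo-2H-chromen-8-yl)oxy]benzaldehyde F7.
- Wittig olefination–lactonisation with 2 (PhNEt2, reflux) should give 8-{[5,7-bis(methoxymethoxy)-2-oxo-2H-chromen-8-yl]oxy}-7-methoxy-2H-chromen-2-one F8.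
- HCl in MeOH should give 17.

**Step 7.** The reacting C–H lies between a hydroxyl and a bulky silyl ether, so C–C bond formation may be slow. Acid-induced desilylation before lactonisation would allow closure on the wrong oxygen, and a second annulation at the other flanking hydroxyl is possible with excess 14.

Fallback, from 13 to 16: carbonyl chemistry replaces the palladium step. Vilsmeier–Haack formylation should give 2,4-dihydroxy-3-[(7-methoxy-2-oxo-2H-chromen-8-yl)oxy]-6-[(triisopropylsilyl)oxy]benzaldehyde F9. Wittig olefination–lactonisation with 2 as in step 1 should then give 16.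

**Step 4.** Acylation may occur at oxygen or at the central carbon of diene 8 instead of its terminus, and 11 may lactonise during work-up or chromatography.

Fallback, from 7 to 11: coupling of 7 with N,O-dimethylhydroxylamine hydrochloride (EDC·HCl, i-Pr2NEt) should give N-methoxy-2-[(7-methoxy-2-oxo-2H-chromen-8-yl)oxy]-N-methylacetamide F10. Acylation of the dianion of methyl acetoacetate (NaH, then n-BuLi, THF, −78 °C) with F10, then acidic quench, should give 11. The low temperature is meant to keep the dianion from adding to the ring A lactone.

## Further compounds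

F1 | step 5 | 3,5-bis(benzyloxy)-2-bromobenzaldehyde | O=Cc1cc(OCc2ccccc2)cc(OCc2ccccc2)c1Br
F2 | step 5 | 3,5-bis(benzyloxy)-2-[(7-methoxy-2-oxo-2H-chromen-8-yl)oxy]benzaldehyde | COc1ccc2ccc(=O)oc2c1Oc1c(C=O)cc(OCc2ccccc2)cc1OCc1ccccc1
F3 | step 5 | 3,5-bis(benzyloxy)-2-[(7-methoxy-2-oxo-2H-chromen-8-yl)oxy]phenyl formate | COc1ccc2ccc(=O)oc2c1Oc1c(OC=O)cc(OCc2ccccc2)cc1OCc1ccccc1
F4 | step 5 | 8-[2,4-bis(benzyloxy)-6-hydroxyphenoxy]-7-methoxy-2H-chromen-2-one | COc1ccc2ccc(=O)oc2c1Oc1c(O)cc(OCc2ccccc2)cc1OCc1ccccc1
F5 | step 5 | 8-{[5,7-bis(benzyloxy)-2-oxo-2H-chromen-8-yl]oxy}-7-methoxy-2H-chromen-2-one | COc1ccc2ccc(=O)oc2c1Oc1c(OCc2ccccc2)cc(OCc2ccccc2)c2ccc(=O)oc12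
F6 | step 6 | 2,4,6-trihydroxy-3-[(7-methoxy-2-oxo-2H-chromen-8-yl)oxy]benzaldehyde | COc1ccc2ccc(=O)oc2c1Oc1c(O)cc(O)c(C=O)c1O
F7 | step 6 | 2-hydroxy-4,6-bis(methoxymethoxy)-3-[(7-methoxy-2-oxo-2H-chromen-8-yl)oxy]benzaldehyde | COCOc1cc(OCOC)c(C=O)c(O)c1Oc1c(OC)ccc2ccc(=O)oc12
F8 | step 6 | 8-{[5,7-bis(methoxymethoxy)-2-oxo-2H-chromen-8-yl]oxy}-7-methoxy-2H-chromen-2-one | COCOc1cc(OCOC)c2ccc(=O)oc2c1Oc1c(OC)ccc2ccc(=O)oc12
F9 | step 7 | 2,4-dihydroxy-3-[(7-methoxy-2-oxo-2H-chromen-8-yl)oxy]-6-[(triisopropylsilyl)oxy]benzaldehyde | COc1ccc2ccc(=O)oc2c1Oc1c(O)cc(O[Si](C(C)C)(C(C)C)C(C)C)c(C=O)c1O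
F10 | step 4 | N-methoxy-2-[(7-methoxy-2-oxo-2H-chromen-8-yl)oxy]-N-methylacetamide | CON(C)C(=O)COc1c(OC)ccc2ccc(=O)oc12
A1 | alternative 1 | 2,4-bis(benzyloxy)-6-(methoxymethoxy)phenol | COCOc1cc(OCc2ccccc2)cc(OCc2ccccc2)c1O
A2 | alternative 1 | methyl (6E)-4-[2,4-bis(benzyloxy)-6-(methoxymethoxy)phenoxy]-7-methoxy-3,5-dioxohept-6-enoate (racemic at C4) | CO/C=C/C(=O)C(Oc1c(OCOC)cc(OCc2ccccc2)cc1OCc1ccccc1)C(=O)CC(=O)OC
A3 | alternative 1 | methyl 3-[2,4-bis(benzyloxy)-6-(methoxymethoxy)phenoxy]-2,4-dihydroxybenzoate | COC(=O)c1ccc(O)c(Oc2c(OCOC)cc(OCc3ccccc3)cc2OCc2ccccc2)c1O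
A4 | alternative 2 | 5,7-bis(benzyloxy)-8-hydroxy-2H-chromen-2-one | O=c1ccc2c(OCc3ccccc3)cc(OCc3ccccc3)c(O)c2o1
A5 | alternative 2 | methyl 6-{[5,7-bis(benzyloxy)-2-oxo-2H-chromen-8-yl]oxy}-3-[(tert-butyldimethylsilyl)oxy]-5-oxohexanoate (racemic) | COC(=O)CC(O[Si](C)(C)C(C)(C)C)CC(=O)COc1c(OCc2ccccc2)cc(OCc2ccccc2)c2ccc(=O)oc12
A6 | alternative 2 | 5,7-bis(benzyloxy)-8-(2,6-dihydroxyphenoxy)-2H-chromen-2-one | Oc1cccc(O)c1Oc1c(OCc2ccccc2)cc(OCc2ccccc2)c2ccc(=O)oc12
A7 | alternative 3 | {[2-[2,4-bis(benzyloxy)-6-(methoxymethoxy)phenoxy]-1,3-dimethoxybuta-1,3-dien-1-yl]oxy}trimethylsilane (geometry undefined) | COC(=C)C(Oc1c(OCOC)cc(OCc2ccccc2)cc1OCc1ccccc1)=C(OC)O[Si](C)(C)C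
A8 | alternative 3 | propynal | C#CC=O
A9 | alternative 3 | 3-[2,4-bis(benzyloxy)-6-(methoxymethoxy)phenoxy]-2-hydroxy-4-methoxybenzaldehyde | COc1ccc(C=O)c(O)c1Oc1c(OCOC)cc(OCc2ccccc2)cc1OCc1ccccc1
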